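**Pl an**

- Numbering: lactone C1(=O), O2, C3; ring A = C3a, C4, C5, C6, C7, C7a; side chain C1' to C14'; C3 and C13' are both (S). Ring A bears oxygen on the alternate carbons C5 and C7, the carboxyl carbon C1 on C7a and C3 on C3a. This is the pattern of a folded 3,5,7-triketo acid, so ring A can be closed by an aldol between C7a and C3a.
- Cuts, in retrosynthetic order: the two O–CH3 bonds; the lactone bond O2–C1; C7a–C3a (aldol aromatization); C3a–C4 (Claisen-type acylation); C5–C6 (acetylation of the dioxinone); C11'–C12' (cross-metathesis, then hydrogenation); C1'–C2' (epoxide opening).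
- Forward: the chain (future C3a, C3, C1'–C14') is joined first and turned into a bis-silylated Weinreb amide, which acylates the dianion of the acetylated dioxinone. Ring A then forms by aldol aromatization, ring B (the lactone) closes on desilylation, and the phenols are methylated last.
- Stereochemistry: C3 is C2 of methyl (S)-glycidate and C13' is the carbinol carbon of (S)-but-3-en-2-ol. Neither carbon takes part in a bond-forming step and no stereocenter is set by a reagent.

Key step: step 8

TBS = tert-butyldimethylsilyl.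

**Route**

Step 1
Reactants: 1 11-bromoundec-1-ene; 2 methyl (2S)-oxirane-2-carboxylate
Product: 4 methyl (2S)-2-hydroxytetradec-13-enoate, via undec-10-enylmagnesium bromide 3 (not isolated)
Conditions: Mg, THF, rt; then CuBr·SMe2 (10 mol %), 2, THF, −78 → −30 °C
Reagents that add atoms: none
Why: Copper-catalysed Grignard opening of a glycidic ester is an SN2 attack at the unsubstituted epoxide carbon that outruns carbonyl addition at low temperature, so C2 of 2 is not touched and should become the (S)-carbinol of 4.

Step 2
Reactants: 4 methyl (2S)-2-hydroxytetradec-13-enoate; 5 (2S)-but-3-en-2-ol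
Product: 6 methyl (2S,13E,15S)-2,15-dihydroxyhexadec-13-enoate
Conditions: 5 (4 equiv), second-generation Grubbs catalyst (H2IMes)(PCy3)Cl2Ru=CHPh (5 mol %), CH2Cl2, 40 °C
Reagents that add atoms: none
Why: Olefin cross-metathesis of a terminal alkene with an excess of a slowly homodimerizing secondary allylic alcohol should favour the cross product with loss of ethene, the carbinol carbon of 5 is not involved, and any Z isomer converges in the next step.

Step 3
Reactants: 6 methyl (2S,13E,15S)-2,15-dihydroxyhexadec-13-enoate
Product: 7 methyl (2S,15S)-2,15-dihydroxyhexadecanoate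
Conditions: H2 (1 atm), PtO2, EtOAc, rt
Reagents that add atoms: none
Why: Catalytic hydrogenation of the disubstituted alkene over platinum should saturate C13–C14 with little isomerization of the allylic alcohol to a ketone and without touching the ester or either stereocenter.

Step 4
Reactants: 7 methyl (2S,15S)-2,15-dihydroxyhexadecanoate
Product: 8 methyl (2S,15S)-2,15-bis(tert-butyldimethylsilyloxy)hexadecanoate
Conditions: TBSCl (3 equiv), imidazole (6 equiv), DMF, rt
Reagents that add atoms: tert-butyldimethylsilyl chloride, CC(C)(C)[Si](C)(C)Cl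
Why: Imidazole-promoted silylation protects both secondary alcohols in one operation as TBS ethers, which should survive amide formation, enolate acylation and amine base and fall off together under acid at the end.

Step 5
Reactants: 8 methyl (2S,15S)-2,15-bis(tert-butyldimethylsilyloxy)hexadecanoate
Product: 9 (2S,15S)-2,15-bis(tert-butyldimethylsilyloxy)-N-methoxy-N-methylhexadecanamide
Conditions: MeNH(OMe)·HCl (1.6 equiv), iPrMgCl (3.2 equiv), THF, −20 → 0 °C
Reagents that add atoms: N,O-dimethylhydroxylamine hydrochloride, CNOC.Cl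
Why: Aminolysis of the methyl ester by the chloromagnesium amide of N,O-dimethylhydroxylamine (Weinreb amide synthesis) is fast below 0 °C and is routinely applied to alpha-silyloxy esters without loss of configuration.

Step 6
Reactants: 10 2,2,6-trimethyl-4H-1,3-dioxin-4-one
Product: 12 2,2-dimethyl-6-(2-oxopropyl)-4H-1,3-dioxin-4-one, via dioxinone lithium dienolate 11 (not isolated)
Conditions: LiN(SiMe3)2 (2 equiv), THF, −78 °C; then AcCl, −78 °C
Reagents that add atoms: acetyl chloride, CC(Cl)=O
Why: The lithium dienolate of the dioxinone is acylated at its gamma carbon (vinylogous Claisen acylation), and the second equivalent of base takes up the more acidic keto-dioxinone as its enolate so that it is not acylated again.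

Step 7
Reactants: 12 2,2-dimethyl-6-(2-oxopropyl)-4H-1,3-dioxin-4-one; 9 (2S,15S)-2,15-bis(tert-butyldimethylsilyloxy)-N-methoxy-N-methylhexadecanamide
Product: 14 6-[(5S,18S)-5,18-bis(tert-butyldimethylsilyloxy)-2,4-dioxononadecyl]-2,2-dimethyl-4H-1,3-dioxin-4-one, via keto-dioxinone dilithium dienolate 13 (not isolated)
Conditions: 12 (2.5 equiv), LiN(iPr)2 (2.1 equiv per 12), THF, −78 °C; then 9, −78 → −30 °C
Reagents that add atoms: none
Why: Claisen-type C-acylation of a 1,3-dicarbonyl dianion takes place at the last-formed terminal carbanion, and the N-methoxy-N-methyl amide acylates once only and at a temperature low enough to leave its alpha-silyloxy stereocenter untouched.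

Step 8
Reactants: 14 6-[(5S,18S)-5,18-bis(tert-butyldimethylsilyloxy)-2,4-dioxononadecyl]-2,2-dimethyl-4H-1,3-dioxin-4-one
Product: 16 5-[(1S,14S)-1,14-bis(tert-butyldimethylsilyloxy)pentadecyl]-7-hydroxy-2,2-dimethyl-4H-1,3-benzodioxin-4-one, via cyclic aldol carbinol 15 (not isolated)
Conditions: Et3N (2 equiv), CH2Cl2, rt
Reagents that add atoms: none
Why: Et3N removes the doubly activated proton between the dioxinone and the central ketone, and the extended enolate attacks the alpha-silyloxy ketone (future C3a) through the dioxinone alpha carbon (future C7a) to give carbinol 15; E1cB loss of water and enolization of the remaining ketone to the C5 phenol then lead to the arene. The closest known reaction type is the base-mediated aldol aromatization of diketo-dioxinones and 3,5,7-triketo esters to resorcylates. Ring A closes in a 6-(enolendo)-exo-trig mode. No lasting stereocenter is created, since the two sp3 ring carbons of 15 become aromatic, and the C3 center should be kept because the 1,3-diketone enolizes between its carbonyl groups and not toward C3 and the base is only a weak amine. The step needs C- over O-cyclization and the C7a-to-C3a fold over Claisen or pyranone modes; the dioxinone secures this by locking the carboxyl carbon C1 and the C7 oxygen in a cyclic acyl ketal that cannot serve as an acyl donor, which leaves its alpha carbon as the only nucleophile within six-ring reach of the terminal ketone, itself activated by the alpha-silyloxy group.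

Step 9
Reactants: 16 5-[(1S,14S)-1,14-bis(tert-butyldimethylsilyloxy)pentadecyl]-7-hydroxy-2,2-dimethyl-4H-1,3-benzodioxin-4-one
Product: 18 (3S)-5,7-dihydroxy-3-[(13S)-13-hydroxytetradecyl]-2-benzofuran-1(3H)-one, via desilylated benzodioxinone diol 17 (not isolated)
Conditions: 3 M aq. HCl, THF, 45 °C
Reagents that add atoms: none
Why: Acid hydrolysis cleaves both silyl ethers, and the freed benzylic hydroxyl should then attack the neighbouring acyl ketal carbonyl in a 5-exo-trig lactonization (intramolecular transesterification) that expels acetone and the C7 phenol, with retention at C3 because its C–O bond is never broken.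

Step 10
Reactants: 18 (3S)-5,7-dihydroxy-3-[(13S)-13-hydroxytetradecyl]-2-benzofuran-1(3H)-one
Product: 19 (3S)-3-[(13S)-13-hydroxytetradecyl]-5,7-dimethoxy-2-benzofuran-1(3H)-one
Conditions: MeI (5 equiv), K2CO3 (5 equiv), acetone, reflux
Reagents that add atoms: iodomethane, CI
Why: Williamson O-methylation with carbonate base should alkylate both phenols, while the secondary alcohol and the C3–H bond are far too weakly acidic to react.

**Compound list**

1 | 11-bromoundec-1-ene | C=CCCCCCCCCCBr | starting material
2 | methyl (2S)-oxirane-2-carboxylate (methyl (S)-glycidate) | COC(=O)[C@@H]1CO1 | starting material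
3 | undec-10-enylmagnesium bromide (formed in the flask) | C=CCCCCCCCCC[Mg]Br | intermediate
4 | methyl (2S)-2-hydroxytetradec-13-enoate | COC(=O)[C@@H](O)CCCCCCCCCCC=C | intermediate
5 | (2S)-but-3-en-2-ol | C=C[C@H](C)O | starting material
6 | methyl (2S,13E,15S)-2,15-dihydroxyhexadec-13-enoate | COC(=O)[C@@H](O)CCCCCCCCCC/C=C/[C@H](C)O | intermediate
7 | methyl (2S,15S)-2,15-dihydroxyhexadecanoate | COC(=O)[C@@H](O)CCCCCCCCCCCC[C@H](C)O | intermediate
8 | methyl (2S,15S)-2,15-bis(tert-butyldimethylsilyloxy)hexadecanoate | COC(=O)[C@@H](O[Si](C)(C)C(C)(C)C)CCCCCCCCCCCC[C@H](C)O[Si](C)(C)C(C)(C)C | intermediate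
9 | (2S,15S)-2,15-bis(tert-butyldimethylsilyloxy)-N-methoxy-N-methylhexadecanamide | CON(C)C(=O)[C@@H](O[Si](C)(C)C(C)(C)C)CCCCCCCCCCCC[C@H](C)O[Si](C)(C)C(C)(C)C | intermediate
10 | 2,2,6-trimethyl-4H-1,3-dioxin-4-one | CC1=CC(=O)OC(C)(C)O1 | starting material
11 | lithium dienolate of 10 (formed in the flask) | C=C1C=C(O[Li])OC(C)(C)O1 | intermediate
12 | 2,2-dimethyl-6-(2-oxopropyl)-4H-1,3-dioxin-4-one | CC(=O)CC1=CC(=O)OC(C)(C)O1 | intermediate
13 | dilithium dienolate of 12 (formed in the flask) | C=C(O[Li])C=C1C=C(O[Li])OC(C)(C)O1 | intermediate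
14 | 6-[(5S,18S)-5,18-bis(tert-butyldimethylsilyloxy)-2,4-dioxononadecyl]-2,2-dimethyl-4H-1,3-dioxin-4-one | CC1(C)OC(=O)C=C(CC(=O)CC(=O)[C@@H](O[Si](C)(C)C(C)(C)C)CCCCCCCCCCCC[C@H](C)O[Si](C)(C)C(C)(C)C)O1 | intermediate
15 | 5-[(1S,14S)-1,14-bis(tert-butyldimethylsilyloxy)pentadecyl]-5-hydroxy-2,2-dimethyl-4a,5-dihydro-4H-1,3-benzodioxine-4,7(6H)-dione, epimers at C4a and C5 (formed in the flask) | CC1(C)OC(=O)C2C(=CC(=O)CC2(O)[C@@H](O[Si](C)(C)C(C)(C)C)CCCCCCCCCCCC[C@H](C)O[Si](C)(C)C(C)(C)C)O1 | intermediate
16 | 5-[(1S,14S)-1,14-bis(tert-butyldimethylsilyloxy)pentadecyl]-7-hydroxy-2,2-dimethyl-4H-1,3-benzodioxin-4-one | CC1(C)OC(=O)c2c(O1)cc(O)cc2[C@@H](O[Si](C)(C)C(C)(C)C)CCCCCCCCCCCC[C@H](C)O[Si](C)(C)C(C)(C)C | intermediate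
17 | 5-[(1S,14S)-1,14-dihydroxypentadecyl]-7-hydroxy-2,2-dimethyl-4H-1,3-benzodioxin-4-one (formed in the flask) | CC1(C)OC(=O)c2c(O1)cc(O)cc2[C@@H](O)CCCCCCCCCCCC[C@H](C)O | intermediate
18 | (3S)-5,7-dihydroxy-3-[(13S)-13-hydroxytetradecyl]-2-benzofuran-1(3H)-one | Oc1cc(O)c2c(c1)[C@H](CCCCCCCCCCCC[C@H](C)O)OC2=O | intermediate
19 | (3S)-3-[(13S)-13-hydroxytetradecyl]-5,7-dimethoxy-2-benzofuran-1(3H)-one | COc1cc(OC)c2c(c1)[C@H](CCCCCCCCCCCC[C@H](C)O)OC2=O | target

**Step count and risks**

Total step count: 10. Longest linear sequence: 9 steps (steps 1–5 and 7–10, from 1 to 19); step 6 is a one-step side branch.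

Steps most likely to fail:

Step 7. The hindered alpha-silyloxy amide may acylate slowly, so that proton transfer to the dianion (return of 9, or erosion of configuration at its C2) or O-acylation takes over. The fallback lowers the oxidation level of the electrophile and sets out from 9. Reduction with iBu2AlH (THF, −78 °C) should give the aldehyde (2S,15S)-2,15-bis(tert-butyldimethylsilyloxy)hexadecanal F1. This much stronger electrophile adds the terminal carbanion of dianion 13 at −78 °C in an aldol addition to give 6-[(5S,18S)-5,18-bis(tert-butyldimethylsilyloxy)-4-hydroxy-2-oxononadecyl]-2,2-dimethyl-4H-1,3-dioxin-4-one F2 as a mixture of carbinol epimers. Dess–Martin periodinane (CH2Cl2, 0 °C) then oxidizes the secondary alcohol, and both epimers converge on 14.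

Step 8. The closure may stall at the aldol carbinol, or the dioxinone alpha carbon may be too weak a nucleophile toward the branched ketone, so that O-cyclization to a pyranone competes. The fallback unmasks the carboxyl before the ring is closed and sets out from 14.
- Heating in toluene with MeOH (110 °C) should expel acetone by retro-[4+2] cleavage to the acyl ketene (8S,21S)-8,21-bis(tert-butyldimethylsilyloxy)docos-1-ene-1,3,5,7-tetrone F3.
- Methanol traps it as methyl (8S,21S)-8,21-bis(tert-butyldimethylsilyloxy)-3,5,7-trioxodocosanoate F4.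
- With Cs2CO3 in MeOH, then AcOH, the C2 methylene of this open triketo ester (a better carbon nucleophile, flanked by ester and ketone) should close the same C7a–C3a bond through methyl 2-[(1S,14S)-1,14-bis(tert-butyldimethylsilyloxy)pentadecyl]-2-hydroxy-4,6-dioxocyclohexane-1-carboxylate F5.
- Dehydration gives the resorcylate methyl 6-[(1S,14S)-1,14-bis(tert-butyldimethylsilyloxy)pentadecyl]-2,4-dihydroxybenzoate F6.
- Under the conditions of step 9 the silyl groups are lost to give methyl 6-[(1S,14S)-1,14-dihydroxypentadecyl]-2,4-dihydroxybenzoate F7, whose benzylic hydroxyl displaces methanol from the ester, and the route is rejoined at 18.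

Step 2. Ruthenium hydride species may isomerize the allylic alcohol to a methyl ketone, which would erase the C15 carbinol, or homodimerization of 4 may dominate. The fallback moves the origin of this stereocenter from the chiral pool to reagent control and sets out from 4. Cross-metathesis with but-3-en-2-one (an electron-poor partner that neither homodimerizes readily nor isomerizes) and the same catalyst, second-generation Grubbs catalyst (H2IMes)(PCy3)Cl2Ru=CHPh, should give the enone methyl (2S,13E)-2-hydroxy-15-oxohexadec-13-enoate F8. Corey–Bakshi–Shibata reduction with (R)-2-methyl-CBS-oxazaborolidine and catecholborane (toluene, −78 °C) should then deliver hydride to the face that gives the (15S) allylic alcohol, returning to 6.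

Further compounds
F1 | step 7 | (2S,15S)-2,15-bis(tert-butyldimethylsilyloxy)hexadecanal | O=C[C@@H](O[Si](C)(C)C(C)(C)C)CCCCCCCCCCCC[C@H](C)O[Si](C)(C)C(C)(C)C
F2 | step 7 | 6-[(5S,18S)-5,18-bis(tert-butyldimethylsilyloxy)-4-hydroxy-2-oxononadecyl]-2,2-dimethyl-4H-1,3-dioxin-4-one (C4 epimers) | CC1(C)OC(=O)C=C(CC(=O)CC(O)[C@@H](O[Si](C)(C)C(C)(C)C)CCCCCCCCCCCC[C@H](C)O[Si](C)(C)C(C)(C)C)O1
F3 | step 8 | (8S,21S)-8,21-bis(tert-butyldimethylsilyloxy)docos-1-ene-1,3,5,7-tetrone (acyl ketene) | O=C=CC(=O)CC(=O)CC(=O)[C@@H](O[Si](C)(C)C(C)(C)C)CCCCCCCCCCCC[C@H](C)O[Si](C)(C)C(C)(C)C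
F4 | step 8 | methyl (8S,21S)-8,21-bis(tert-butyldimethylsilyloxy)-3,5,7-trioxodocosanoate | COC(=O)CC(=O)CC(=O)CC(=O)[C@@H](O[Si](C)(C)C(C)(C)C)CCCCCCCCCCCC[C@H](C)O[Si](C)(C)C(C)(C)C
F5 | step 8 | methyl 2-[(1S,14S)-1,14-bis(tert-butyldimethylsilyloxy)pentadecyl]-2-hydroxy-4,6-dioxocyclohexane-1-carboxylate (ring epimers) | COC(=O)C1C(=O)CC(=O)CC1(O)[C@@H](O[Si](C)(C)C(C)(C)C)CCCCCCCCCCCC[C@H](C)O[Si](C)(C)C(C)(C)C
F6 | step 8 | methyl 6-[(1S,14S)-1,14-bis(tert-butyldimethylsilyloxy)pentadecyl]-2,4-dihydroxybenzoate | COC(=O)c1c(O)cc(O)cc1[C@@H](O[Si](C)(C)C(C)(C)C)CCCCCCCCCCCC[C@H](C)O[Si](C)(C)C(C)(C)C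
F7 | step 8 | methyl 6-[(1S,14S)-1,14-dihydroxypentadecyl]-2,4-dihydroxybenzoate | COC(=O)c1c(O)cc(O)cc1[C@@H](O)CCCCCCCCCCCC[C@H](C)O
F8 | step 2 | methyl (2S,13E)-2-hydroxy-15-oxohexadec-13-enoate | COC(=O)[C@@H](O)CCCCCCCCCC/C=C/C(C)=O
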